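Late in the epsilon run the substrate falls more slowly: 53.0% at 25.0 h, 47.5% at 40.0 h. So when you repeat this, watch the coupling partner and keep its books.

| flask | substrate | fresh partner | coupling partner | remark | time |
|---|---|---|---|---|---|
| epsilon | 0.39 M | 0.18 M | 0.41 M | run made earlier |  |
| flask | 0.39 M | 0.351 M | 0.410 M |  | 15 d |

- epsilon (time / h: target / %, substrate / %): 10.0: 3.7, 67.2; 20.0: 11.4, 57.1; 25.0: 16.4, 53.0; 40.0: 23.1, 47.5

(readings scatter by 1 percentage point)

- the moment within 15 d at which there is most target
- the amount of target, in percent of the substrate charged, at that time

Here is my own ledger, with the coupling partner as limiting reagent. In the epsilon run the substrate has taken 0.205 M by the last reading. Enter the fresh partner's whole charge, 0.18 M, as well. Together that makes 0.385 M, a little less than the 0.41 M charged, so the books come close.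

I therefore freeze one entry: [fresh partner] takes its charge of coupling partner first, and the spare, [coupling partner] minus [fresh partner], goes to substrate as open intermediate. Each target needs one open and one second intermediate. The ledger figure, an estimate and not a bound, is the smallest of the spare, the fresh partner charge and the substrate charge, in percent of the substrate charged. For this flask the spare is 0.0590 M, so the ledger figure is 15.1%. I commit to about that.

The forecast says 33% at 4 d, on this ground: "Doubling fresh partner diverts more coupling partner to the second intermediate". My ledger figure stands lower.

The flask gives 17.0% at 4.15 d.

    substrate + coupling partner → open intermediate (k = 0.00380 L mol⁻¹ min⁻¹)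
    coupling partner + fresh partner → second intermediate (k = 0.0620 L mol⁻¹ min⁻¹)
    open intermediate + second intermediate → target (k = 0.00270 L mol⁻¹ min⁻¹)
    substrate → decomposition product (k = 3.80 × 10⁻⁷ min⁻¹)
    fresh partner + target → over-reaction product (k = 0.00140 L mol⁻¹ min⁻¹)

In this flask, depletion of the coupling partner is the largest single effect on the best: without it the best goes from 17.0% to 88.9%, against 1.4 percentage points for the over-reaction step. The ledger figure sits 1.9 points below this flask's best of 17.0%. In the neighbour charged with 1.0 M of coupling partner, the ledger figure moves to the fresh partner charge, 90.0%, and that neighbour reaches 88.9%. Its books leave 25.9% of its coupling partner over. That neighbour ends with 26% unused.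

(All runs were computed for an exercise.)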